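**Plan**

- Retrosynthesis: the cage is opened at C8–C1 and C11–C7, geranyl and prenyl are taken off C5, and the cyclopentane is opened at C3–C15. The side chain goes back through a 1,2-aryl shift to a benzyl ketone, made from an aryl bromide (ring C1–C5, C9) and a C11–C15 methyl ketone.
- Enabling feature: C3 belongs both to the six-membered triketone ring (C1, C2, C3, C4, C5, C9), a dearomatised benzoylphloroglucinol, and to the cyclopentane (C3, C12, C13, C14, C15). A flat phenol carrying the C12–C15 chain on C3 can therefore close the five-membered ring by alkylating its own ipso carbon.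
- Forward: chain C11–C15 from furan-2(5H)-one (steps 1–4); union with the aryl bromide and aryl shift from C11 to C12 (steps 7–10); cyclopentane by ipso-alkylation (step 13); prenyl and geranyl on C5 (steps 14, 15); last the seven-membered ring (C11–C7) and the bicyclo[3.3.1]nonane (C8–C1) in one cascade (step 18).
- Stereochemistry: C14 from the rhodium/(R)-BINAP 1,4-addition; C12 from a CBS reduction followed by the invertive aryl shift; C3 from C12 through allylic strain in the key step; C5 from alkylation anti to the C12 arm; C7 and C1 from the cage.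

Key step: step 13

Remark: atom numbers are those of the target core (C1 benzoyl bridgehead, C2 and C4 ketones beside spiro C3, C5 geranyl bridgehead, C9 bridging ketone, C6–C7–C8 bridge, C11–C12 link, cyclopentane C3/C12–C15). Enolised triketones are drawn as one tautomer, and the five building blocks listed as starting materials are taken as commercial.

**Route**

Step 1
Reactants: 1 furan-2(5H)-one; 2 potassium trifluoro(prop-1-en-2-yl)borate
Product: 3 (R)-4-(prop-1-en-2-yl)dihydrofuran-2(3H)-one
Conditions: [Rh(cod)2]BF4 (3 mol%), (R)-BINAP (3.3 mol%), toluene/H2O 10:1, 100 °C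
Reagents that add atoms: none
Why: Rhodium-catalysed asymmetric 1,4-addition of an alkenyltrifluoroborate to the butenolide (Hayashi–Miyaura reaction), in which the (R)-BINAP complex should add the isopropenyl group to one enantiotopic face and set C14 as R, the ligand antipode being used if the sense proves opposite.

Step 2
Reactants: 3 (R)-4-(prop-1-en-2-yl)dihydrofuran-2(3H)-one
Product: 5 (S)-3,3-dimethyl-4-(prop-1-en-2-yl)dihydrofuran-2(3H)-one, via trans-3-methyl lactone 4 (not isolated)
Conditions: LiN(iPr)2 (1.1 equiv), MeI, THF, −78 °C; then LiN(iPr)2 (1.2 equiv), MeI, DMPU, −78 → 0 °C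
Reagents that add atoms: iodomethane, CI
Why: Two successive lactone enolate alkylations build the quaternary C13; C14 lies β to the carbonyl and cannot epimerise, and its descriptor changes from R to S only because C13 gains CIP priority.

Step 3
Reactants: 5 (S)-3,3-dimethyl-4-(prop-1-en-2-yl)dihydrofuran-2(3H)-one
Product: 6 (S)-5-hydroxy-3,3-dimethyl-4-(prop-1-en-2-yl)pentan-2-one
Conditions: MeLi (1.05 equiv), THF, −78 °C; H2O
Reagents that add atoms: methyllithium, [Li]C
Why: Organolithium addition to a lactone should stop at the lithium hemiketal, which the two α-methyl groups shield from a second addition, so that work-up releases the methyl ketone (C11, C12) in equilibrium with its cyclic hemiketal.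

Step 4
Reactants: 6 (S)-5-hydroxy-3,3-dimethyl-4-(prop-1-en-2-yl)pentan-2-one
Product: 7 (S)-5-(tert-butyldimethylsilyloxy)-3,3-dimethyl-4-(prop-1-en-2-yl)pentan-2-one
Conditions: TBSCl, imidazole, DMF, 0 °C → rt
Reagents that add atoms: tert-butyldimethylsilyl chloride, CC(C)(C)[Si](C)(C)Cl
Why: Silylation of the primary hydroxyl of the open-chain tautomer drains the hemiketal equilibrium and masks the C15 oxygen, which would otherwise be alkylated by or interfere with the ketone enolate in step 7.

Step 5
Reactants: 8 2,4,6-trihydroxybenzophenone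
Product: 9 2,4,6-tris(methoxymethoxy)benzophenone
Conditions: MOMCl (3.6 equiv), NaH (3.6 equiv), DMF, 0 °C → rt
Reagents that add atoms: chloromethyl methyl ether, COCCl
Why: Williamson ether synthesis on all three phenols, NaH being needed for the two hydroxyls that are hydrogen-bonded to the ketone.

Step 6
Reactants: 9 2,4,6-tris(methoxymethoxy)benzophenone
Product: 10 3-bromo-2,4,6-tris(methoxymethoxy)benzophenone
Conditions: NBS (1.0 equiv), MeCN, 0 °C
Reagents that add atoms: N-bromosuccinimide, O=C1CCC(=O)N1Br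
Why: Electrophilic aromatic bromination at one of the two equivalent ring positions flanked by two alkoxy groups, the benzoyl ring being deactivated and one equivalent of reagent limiting dibromination.

Step 7
Reactants: 7 (S)-5-(tert-butyldimethylsilyloxy)-3,3-dimethyl-4-(prop-1-en-2-yl)pentan-2-one; 10 3-bromo-2,4,6-tris(methoxymethoxy)benzophenone
Product: 11 (S)-1-[3-benzoyl-2,4,6-tris(methoxymethoxy)phenyl]-5-(tert-butyldimethylsilyloxy)-3,3-dimethyl-4-(prop-1-en-2-yl)pentan-2-one
Conditions: Pd2(dba)3 (2 mol%), XPhos (5 mol%), NaOtBu (1.5 equiv), toluene, 70 °C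
Reagents that add atoms: none
Why: Palladium-catalysed α-arylation of a ketone enolate, in which ketone 7 can enolise only toward its methyl group (C11), the bulky biarylphosphine tolerates the doubly ortho-substituted bromide, and the hindered product enolate resists a second arylation.

Step 8
Reactants: 11 (S)-1-[3-benzoyl-2,4,6-tris(methoxymethoxy)phenyl]-5-(tert-butyldimethylsilyloxy)-3,3-dimethyl-4-(prop-1-en-2-yl)pentan-2-one
Product: 12 (2R,4S)-1-[3-benzoyl-2,4,6-tris(methoxymethoxy)phenyl]-5-(tert-butyldimethylsilyloxy)-3,3-dimethyl-4-(prop-1-en-2-yl)pentan-2-ol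
Conditions: (S)-Me-CBS (0.3 equiv), catecholborane (1.5 equiv), toluene, −78 → −40 °C; MeOH, then 1 M NaOH wash
Reagents that add atoms: none
Why: Corey–Bakshi–Shibata reduction, in which the tert-alkyl side (C13) acts as the large and the benzylic CH2 (C11) as the small group, so the S catalyst should give the 12R alcohol; catecholborane at this temperature should leave the isopropenyl group and the benzophenone carbonyl (shielded by two ortho ethers) alone, and the minor C12 epimer is a diastereomer removable by chromatography.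

Step 9
Reactants: 12 (2R,4S)-1-[3-benzoyl-2,4,6-tris(methoxymethoxy)phenyl]-5-(tert-butyldimethylsilyloxy)-3,3-dimethyl-4-(prop-1-en-2-yl)pentan-2-ol
Product: 13 (2S,4R)-5-[3-benzoyl-2,4,6-tris(methoxymethoxy)phenyl]-3,3-dimethyl-2-(prop-1-en-2-yl)pentane-1,4-diol
Conditions: Bu4NF, THF, 0 °C → rt
Reagents that add atoms: none
Why: Fluoride desilylation of the primary silyl ether, to which aryl methoxymethyl ethers and the diaryl ketone are inert.

Step 10
Reactants: 13 (2S,4R)-5-[3-benzoyl-2,4,6-tris(methoxymethoxy)phenyl]-3,3-dimethyl-2-(prop-1-en-2-yl)pentane-1,4-diol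
Product: 15 (2S,4S)-4-[3-benzoyl-2,4,6-tris(methoxymethoxy)phenyl]-5-hydroxy-3,3-dimethyl-2-(prop-1-en-2-yl)pentyl methanesulfonate, via bis-mesylate 14 (not isolated)
Conditions: Ms2O (2.5 equiv), Et3N, CH2Cl2, −20 °C; then THF/H2O, NaHCO3, rt
Reagents that add atoms: methanesulfonic anhydride, CS(=O)(=O)OS(C)(=O)=O; water, O
Why: Sulfonylation of both hydroxyls followed by neighbouring-group participation (phenonium rearrangement): the secondary mesylate at C12, closed to direct substitution by the adjacent quaternary C13, is displaced from the rear by the electron-rich aryl ring and water opens the bridged ion at the unhindered C11, a stereospecific 1,2-aryl shift that inverts C12 (12R carbinol to 12S aryl-bearing centre) and leaves the unassisted primary C15 mesylate in place.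

Step 11
Reactants: 15 (2S,4S)-4-[3-benzoyl-2,4,6-tris(methoxymethoxy)phenyl]-5-hydroxy-3,3-dimethyl-2-(prop-1-en-2-yl)pentyl methanesulfonate
Product: 16 (2S,4S)-4-[3-benzoyl-2,4,6-tris(methoxymethoxy)phenyl]-5-(tert-butyldiphenylsilyloxy)-3,3-dimethyl-2-(prop-1-en-2-yl)pentyl methanesulfonate
Conditions: TBDPSCl, imidazole, CH2Cl2, rt
Reagents that add atoms: tert-butyldiphenylsilyl chloride, CC(C)(C)[Si](Cl)(c1ccccc1)c1ccccc1
Why: Silylation of the primary alcohol, so that the C11 oxygen can neither displace the mesylate nor condense with the ring carbonyls later, and so that a large group sits on C11 for the facial control in steps 13 and 15.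

Step 12
Reactants: 16 (2S,4S)-4-[3-benzoyl-2,4,6-tris(methoxymethoxy)phenyl]-5-(tert-butyldiphenylsilyloxy)-3,3-dimethyl-2-(prop-1-en-2-yl)pentyl methanesulfonate
Product: 18 (2S,4S)-4-(3-benzoyl-2,4,6-trihydroxyphenyl)-5-(tert-butyldiphenylsilyloxy)-3,3-dimethyl-2-(prop-1-en-2-yl)pentyl methanesulfonate, via tris(trimethylsilyl) ether 17 (not isolated)
Conditions: TMSOTf (6 equiv), 2,2′-bipyridyl (9 equiv), CH2Cl2, 0 °C; then H2O, rt
Reagents that add atoms: none
Why: Cleavage of aryl methoxymethyl ethers by silyl triflate/bipyridyl, which exchanges them for trimethylsilyl ethers through bipyridinium salts under buffered conditions and hydrolyses these on addition of water, sparing the mesylate, the silyl ether and the isopropenyl group.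

Step 13
Reactants: 18 (2S,4S)-4-(3-benzoyl-2,4,6-trihydroxyphenyl)-5-(tert-butyldiphenylsilyloxy)-3,3-dimethyl-2-(prop-1-en-2-yl)pentyl methanesulfonate
Product: 19 (1S,3S)-9-benzoyl-1-[(tert-butyldiphenylsilyloxy)methyl]-6,10-dihydroxy-2,2-dimethyl-3-(prop-1-en-2-yl)spiro[4.5]deca-6,9-dien-8-one (C11 on the C4 side of spiro C3)
Conditions: Cs2CO3 (2.5 equiv), DMF (0.01 M), 0 → 45 °C; pH 4 buffer
Reagents that add atoms: none
Why: Cs2CO3 forms the phenolate, whose ring carbon C3 (ortho to O2 and O4, para to O9) displaces the C15 mesylate in an SN2 step, and the spirodienone formed settles as the enolised triketone. The closest known reactions are the intramolecular ipso-alkylation of phenolates to spirodienones (Ar1-5 participation) and the alkylative dearomatisation of acylphloroglucinols. The cyclopentane (C3, C12, C13, C14, C15) closes in the 5-exo-tet mode. The new stereocentre C3 is controlled by C12: in the transition state C13 stands perpendicular to the ring, the C12 hydrogen eclipses O2, which is buttressed by the benzoyl group, and the bulky silyloxymethyl group turns toward O4 beside the unsubstituted C5, so C15 should attack the face that leaves C11 on the C4 side. The step needs C- over O-alkylation and C3 over C5, which the five-membered closure at C3 secures against seven-membered closure at O2, O4 or C5, with dilution against intermolecular alkylation.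

Step 14
Reactants: 19 spiro triketone (C5–H); 20 1-bromo-3-methylbut-2-ene (prenyl bromide)
Product: 21 7-(3-methylbut-2-en-1-yl) derivative of 19 (prenyl on C5; 12S,14S)
Conditions: NaOMe (2.0 equiv), MeOH, 0 °C
Reagents that add atoms: none
Why: C-alkylation of a vinylogous acid anion by an allylic bromide in a protic solvent, which hydrogen-bonds the oxygens and sends the electrophile to C5, the only unsubstituted ring carbon; no stereocentre forms because C5 stays enolised.

Step 15
Reactants: 21 C5-prenyl spiro triketone; 22 (E)-1-bromo-3,7-dimethylocta-2,6-diene (geranyl bromide)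
Product: 23 C5-quaternary triketone with prenyl on C5 syn to C12 and geranyl anti (C4 and C9 ketones; C2 enol; 12S,14S)
Conditions: NaOMe (2.0 equiv), MeOH, 0 °C → rt
Reagents that add atoms: none
Why: Second C-alkylation at C5 (dearomatised acylphloroglucinol chemistry of the lupulone type) makes C5 quaternary; geranyl bromide should approach the enolate face opposite to the silyloxymethyl arm that C12 holds over C4/C5, which leaves the prenyl group syn to C12 as the cage requires.

Step 16
Reactants: 23 C5-quaternary triketone (C11–OTBDPS)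
Product: 24 primary alcohol (C11–OH) of 23
Conditions: HF·pyridine, THF/pyridine, 0 °C → rt
Reagents that add atoms: none
Why: Desilylation with acidic fluoride avoids the nucleophilic base that could cleave the non-enolisable β-diketone array around C3–C4–C5 by retro-Claisen reaction.

Step 17
Reactants: 24 primary alcohol (C11–OH)
Product: 25 primary iodide (C11–I) of 23
Conditions: I2, PPh3, imidazole, CH2Cl2, 0 °C → rt
Reagents that add atoms: iodine, II
Why: Appel reaction through the alkoxyphosphonium salt; C4 can no longer enolise and the remaining enol oxygens cannot reach C11, so no oxygen should displace the leaving group, and imidazole buffers the acidic enol.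

Step 18
Reactants: 25 primary iodide (C11–I)
Product: 26 CNP0110731.1 (target)
Conditions: fac-Ir(ppy)3 (2 mol%), 2,6-lutidine (2 equiv), MeCN (0.005 M, degassed), blue LEDs, rt
Reagents that add atoms: none
Why: Proposed new method: the excited iridium complex should reduce the C11–I bond, the primary radical should add 7-exo-trig to C7 of the prenyl group (the geranyl group lies on the other ring face), the tertiary C8 radical should be oxidised by the tetravalent iridium formed in the first electron transfer, and the cation should alkylate enol carbon C1 (six-membered closure) with loss of a proton, C7 and C1 being fixed by the geometry of the cage; the closest known reactions are photoredox radical–polar crossover cyclisations of unactivated alkyl iodides and the cation–enol closure of the C1–C8 bond of bicyclo[3.3.1]nonane acylphloroglucinols.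

**Compound list**

1 | furan-2(5H)-one | O=C1OCC=C1 | starting material
2 | potassium trifluoro(prop-1-en-2-yl)borate | [K+].C=C(C)[B-](F)(F)F | starting material
3 | (R)-4-(prop-1-en-2-yl)dihydrofuran-2(3H)-one | O=C1OC[C@@H](C(C)=C)C1 | intermediate
4 | (3S,4R)-3-methyl-4-(prop-1-en-2-yl)dihydrofuran-2(3H)-one (trans) | O=C1OC[C@@H](C(C)=C)[C@@H]1C | intermediate (not isolated)
5 | (S)-3,3-dimethyl-4-(prop-1-en-2-yl)dihydrofuran-2(3H)-one | O=C1OC[C@@H](C(C)=C)C1(C)C | intermediate
6 | (S)-5-hydroxy-3,3-dimethyl-4-(prop-1-en-2-yl)pentan-2-one (open form of the cyclic hemiketal) | CC(=O)C(C)(C)[C@@H](CO)C(C)=C | intermediate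
7 | (S)-5-(tert-butyldimethylsilyloxy)-3,3-dimethyl-4-(prop-1-en-2-yl)pentan-2-one | CC(=O)C(C)(C)[C@@H](CO[Si](C)(C)C(C)(C)C)C(C)=C | intermediate
8 | 2,4,6-trihydroxybenzophenone | O=C(c1ccccc1)c1c(O)cc(O)cc1O | starting material
9 | 2,4,6-tris(methoxymethoxy)benzophenone | O=C(c1ccccc1)c1c(OCOC)cc(OCOC)cc1OCOC | intermediate
10 | 3-bromo-2,4,6-tris(methoxymethoxy)benzophenone | O=C(c1ccccc1)c1c(OCOC)c(Br)c(OCOC)cc1OCOC | intermediate
11 | (S)-1-[3-benzoyl-2,4,6-tris(methoxymethoxy)phenyl]-5-(tert-butyldimethylsilyloxy)-3,3-dimethyl-4-(prop-1-en-2-yl)pentan-2-one | O=C(c1ccccc1)c1c(OCOC)c(CC(=O)C(C)(C)[C@@H](CO[Si](C)(C)C(C)(C)C)C(C)=C)c(OCOC)cc1OCOC | intermediate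
12 | (2R,4S)-1-[3-benzoyl-2,4,6-tris(methoxymethoxy)phenyl]-5-(tert-butyldimethylsilyloxy)-3,3-dimethyl-4-(prop-1-en-2-yl)pentan-2-ol (12R,14S) | O=C(c1ccccc1)c1c(OCOC)c(C[C@@H](O)C(C)(C)[C@@H](CO[Si](C)(C)C(C)(C)C)C(C)=C)c(OCOC)cc1OCOC | intermediate
13 | (2S,4R)-5-[3-benzoyl-2,4,6-tris(methoxymethoxy)phenyl]-3,3-dimethyl-2-(prop-1-en-2-yl)pentane-1,4-diol (12R,14S) | O=C(c1ccccc1)c1c(OCOC)c(C[C@@H](O)C(C)(C)[C@@H](CO)C(C)=C)c(OCOC)cc1OCOC | intermediate
14 | (2S,4R)-5-[3-benzoyl-2,4,6-tris(methoxymethoxy)phenyl]-3,3-dimethyl-2-(prop-1-en-2-yl)pentane-1,4-diyl dimethanesulfonate | O=C(c1ccccc1)c1c(OCOC)c(C[C@@H](OS(C)(=O)=O)C(C)(C)[C@@H](COS(C)(=O)=O)C(C)=C)c(OCOC)cc1OCOC | intermediate (not isolated)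
15 | (2S,4S)-4-[3-benzoyl-2,4,6-tris(methoxymethoxy)phenyl]-5-hydroxy-3,3-dimethyl-2-(prop-1-en-2-yl)pentyl methanesulfonate (12S,14S) | O=C(c1ccccc1)c1c(OCOC)c([C@@H](CO)C(C)(C)[C@@H](COS(C)(=O)=O)C(C)=C)c(OCOC)cc1OCOC | intermediate
16 | (2S,4S)-4-[3-benzoyl-2,4,6-tris(methoxymethoxy)phenyl]-5-(tert-butyldiphenylsilyloxy)-3,3-dimethyl-2-(prop-1-en-2-yl)pentyl methanesulfonate | O=C(c1ccccc1)c1c(OCOC)c([C@@H](CO[Si](c2ccccc2)(c2ccccc2)C(C)(C)C)C(C)(C)[C@@H](COS(C)(=O)=O)C(C)=C)c(OCOC)cc1OCOC | intermediate
17 | (2S,4S)-4-[3-benzoyl-2,4,6-tris(trimethylsilyloxy)phenyl]-5-(tert-butyldiphenylsilyloxy)-3,3-dimethyl-2-(prop-1-en-2-yl)pentyl methanesulfonate | O=C(c1ccccc1)c1c(O[Si](C)(C)C)c([C@@H](CO[Si](c2ccccc2)(c2ccccc2)C(C)(C)C)C(C)(C)[C@@H](COS(C)(=O)=O)C(C)=C)c(O[Si](C)(C)C)cc1O[Si](C)(C)C | intermediate (not isolated)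
18 | (2S,4S)-4-(3-benzoyl-2,4,6-trihydroxyphenyl)-5-(tert-butyldiphenylsilyloxy)-3,3-dimethyl-2-(prop-1-en-2-yl)pentyl methanesulfonate (key-step precursor; 12S,14S) | O=C(c1ccccc1)c1c(O)c([C@@H](CO[Si](c2ccccc2)(c2ccccc2)C(C)(C)C)C(C)(C)[C@@H](COS(C)(=O)=O)C(C)=C)c(O)cc1O | intermediate
19 | (1S,3S)-9-benzoyl-1-[(tert-butyldiphenylsilyloxy)methyl]-6,10-dihydroxy-2,2-dimethyl-3-(prop-1-en-2-yl)spiro[4.5]deca-6,9-dien-8-one; enolised triketone with C5–H, the CH2O arm on C12 lying on the C4 side of spiro C3 and trans to the isopropenyl group (12S,14S) | C=C(C)[C@@H]1C[C@@]2(C(O)=CC(=O)C(C(=O)c3ccccc3)=C2O)[C@@H](CO[Si](c3ccccc3)(c3ccccc3)C(C)(C)C)C1(C)C | intermediate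
20 | 1-bromo-3-methylbut-2-ene (prenyl bromide) | CC(C)=CCBr | starting material
21 | 7-(3-methylbut-2-en-1-yl) derivative of 19 (prenyl on C5; stereocentres as in 19) | C=C(C)[C@@H]1C[C@@]2(C(O)=C(CC=C(C)C)C(=O)C(C(=O)c3ccccc3)=C2O)[C@@H](CO[Si](c3ccccc3)(c3ccccc3)C(C)(C)C)C1(C)C | intermediate
22 | (E)-1-bromo-3,7-dimethylocta-2,6-diene (geranyl bromide) | CC(C)=CCC/C(C)=C/CBr | starting material
23 | spiro triketone with quaternary C5 carrying prenyl (syn to C12) and (E)-geranyl (anti to C12), C1 benzoyl, C2 enol, C4 and C9 ketones, C11–OTBDPS (12S,14S) | C=C(C)[C@@H]1C[C@@]2(C(=O)[C@@](C/C=C(\C)CCC=C(C)C)(CC=C(C)C)C(=O)C(C(=O)c3ccccc3)=C2O)[C@@H](CO[Si](c3ccccc3)(c3ccccc3)C(C)(C)C)C1(C)C | intermediate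
24 | C11 primary alcohol corresponding to 23 | C=C(C)[C@@H]1C[C@@]2(C(=O)[C@@](C/C=C(\C)CCC=C(C)C)(CC=C(C)C)C(=O)C(C(=O)c3ccccc3)=C2O)[C@@H](CO)C1(C)C | intermediate
25 | C11 primary iodide corresponding to 23 | C=C(C)[C@@H]1C[C@@]2(C(=O)[C@@](C/C=C(\C)CCC=C(C)C)(CC=C(C)C)C(=O)C(C(=O)c3ccccc3)=C2O)[C@@H](CI)C1(C)C | intermediate
26 | CNP0110731.1 | C=C(C)[C@@H]1C[C@@]23C(=O)[C@@]4(C/C=C(\C)CCC=C(C)C)C[C@@H](C[C@H]2C1(C)C)C(C)(C)[C@](C(=O)c1ccccc1)(C4=O)C3=O | target

**Step count and risks**

Total steps: 18. Longest linear sequence: 16 steps (steps 1–4 and 7–18, from furan-2(5H)-one); steps 5 and 6 prepare bromide 10 on a side branch.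

Steps most likely to fail:

Step 18. Electron transfer to the unactivated primary iodide may be slow, and hydrogen abstraction by the C11 radical may outrun the slow 7-exo closure. The most serious risk is that the closure proceeds through the rotamer that leaves C8 on the outer face of the new ring; that C7 epimer cannot reach C1, and its C8 radical or cation would only lose a proton. The cation may also be captured at enol oxygen. The fallback is ionic and uses known reactions; it sets out from alcohol 24 and returns at 26. Dess–Martin oxidation should give the C11 aldehyde F1. BF3·OEt2 in CH2Cl2 at −78 °C should then trigger a Prins cyclisation in which C7 of the prenyl group adds to the activated aldehyde and the C8 cation alkylates enol carbon C1. Because the Prins addition is reversible, the C7 epimer that cannot close should revert, so the 11-hydroxy cage compound F2 should collect. Its hydroxyl is removed by Barton–McCombie deoxygenation: thiocarbonyldiimidazole gives the imidazolyl thiocarbonate F3, and Bu3SnH with AIBN in toluene at 90 °C gives 26.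

Step 13. The preference for placing the C11 arm beside O4 rather than O2 rests on allylic strain alone, so attack on the other ring face may give a mixture of C3 epimers; elimination of the mesylate may also compete. The fallback replaces steric bias by a tether; it sets out from 15 and returns at 19. ZnBr2 and propane-1-thiol should remove the three methoxymethyl groups to give the tetrol mesylate F4. tBu2Si(OTf)2 and 2,6-lutidine should join the C11 hydroxyl and O4 (the most acidic phenol, para to the ketone and not hydrogen-bonded to it) in the seven-membered cyclic silylene F5. Cs2CO3 in DMF then effects the same ipso-alkylation through the O2/O9 phenolate; with C11 held next to C4, only the required C3 configuration can form, giving the silylene-bridged spiro enol ether F6. HF·pyridine frees the spiro alcohol F7, and TBDPSCl with imidazole gives 19.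

Step 10. Ionisation of the C12 mesylate may not be followed cleanly by aryl migration and hydration. The returning sulfonate or an ortho ether oxygen may capture C11 (dihydrobenzofuran formation), the arenium ion may lose a methoxymethyl group, or the aryl ring may begin to displace the primary mesylate. The fallback triggers the same aryl shift by redox condensation while C15 is still protected; it sets out from 12 and returns at 16. Mitsunobu reaction (PPh3, diisopropyl azodicarboxylate, 4-nitrobenzoic acid) activates the C12 hydroxyl, the aryl ring migrates with inversion, and the carboxylate captures C11 to give the 4-nitrobenzoate F8. K2CO3 in MeOH gives the C11 alcohol F9, TBDPSCl with imidazole the bis-silyl ether F10, pyridinium p-toluenesulfonate in MeOH removes only the primary tert-butyldimethylsilyl group to give the C15 alcohol F11, and MsCl with Et3N gives 16.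

Further compounds
F1 | step 18 | C11 aldehyde corresponding to 24 | C=C(C)[C@@H]1C[C@@]2(C(=O)[C@@](C/C=C(\C)CCC=C(C)C)(CC=C(C)C)C(=O)C(C(=O)c3ccccc3)=C2O)[C@@H](C=O)C1(C)C
F2 | step 18 | 11-hydroxy derivative of 26 (C11 configuration not controlled; the centre is removed) | C=C(C)[C@@H]1C[C@@]23C(=O)[C@@]4(C/C=C(\C)CCC=C(C)C)C[C@@H](C(O)[C@H]2C1(C)C)C(C)(C)[C@](C(=O)c1ccccc1)(C4=O)C3=O
F3 | step 18 | O-(imidazol-1-ylthiocarbonyl) derivative of F2 | C=C(C)[C@@H]1C[C@@]23C(=O)[C@@]4(C/C=C(\C)CCC=C(C)C)C[C@@H](C(OC(=S)n5ccnc5)[C@H]2C1(C)C)C(C)(C)[C@](C(=O)c1ccccc1)(C4=O)C3=O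
F4 | step 13 | (2S,4S)-4-(3-benzoyl-2,4,6-trihydroxyphenyl)-5-hydroxy-3,3-dimethyl-2-(prop-1-en-2-yl)pentyl methanesulfonate | O=C(c1ccccc1)c1c(O)c([C@@H](CO)C(C)(C)[C@@H](COS(C)(=O)=O)C(C)=C)c(O)cc1O
F5 | step 13 | cyclic di-tert-butylsilylene of F4 joining the C11 oxygen and O4 | O=C(c1ccccc1)c1c(O)c2c(cc1O)O[Si](C(C)(C)C)(C(C)(C)C)OC[C@H]2C(C)(C)[C@@H](COS(C)(=O)=O)C(C)=C
F6 | step 13 | silylene-bridged spiro enol ether (C4–O–Si–O–C11) | C=C(C)[C@@H]1C[C@]23C(O[Si](C(C)(C)C)(C(C)(C)C)OC[C@H]3C1(C)C)=CC(=O)C(C(=O)c4ccccc4)=C2O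
F7 | step 13 | C11 alcohol corresponding to 19 | C=C(C)[C@@H]1C[C@@]2(C(O)=CC(=O)C(C(=O)c3ccccc3)=C2O)[C@@H](CO)C1(C)C
F8 | step 10 | (2S,4S)-2-[3-benzoyl-2,4,6-tris(methoxymethoxy)phenyl]-5-(tert-butyldimethylsilyloxy)-3,3-dimethyl-4-(prop-1-en-2-yl)pentyl 4-nitrobenzoate | O=C(c1ccccc1)c1c(OCOC)c([C@@H](COC(=O)c2ccc(cc2)[N+](=O)[O-])C(C)(C)[C@@H](CO[Si](C)(C)C(C)(C)C)C(C)=C)c(OCOC)cc1OCOC
F9 | step 10 | (2S,4S)-2-[3-benzoyl-2,4,6-tris(methoxymethoxy)phenyl]-5-(tert-butyldimethylsilyloxy)-3,3-dimethyl-4-(prop-1-en-2-yl)pentan-1-ol | O=C(c1ccccc1)c1c(OCOC)c([C@@H](CO)C(C)(C)[C@@H](CO[Si](C)(C)C(C)(C)C)C(C)=C)c(OCOC)cc1OCOC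
F10 | step 10 | C11 tert-butyldiphenylsilyl, C15 tert-butyldimethylsilyl bis-ether of the rearranged diol (12S,14S) | O=C(c1ccccc1)c1c(OCOC)c([C@@H](CO[Si](c2ccccc2)(c2ccccc2)C(C)(C)C)C(C)(C)[C@@H](CO[Si](C)(C)C(C)(C)C)C(C)=C)c(OCOC)cc1OCOC
F11 | step 10 | (2S,4S)-4-[3-benzoyl-2,4,6-tris(methoxymethoxy)phenyl]-5-(tert-butyldiphenylsilyloxy)-3,3-dimethyl-2-(prop-1-en-2-yl)pentan-1-ol | O=C(c1ccccc1)c1c(OCOC)c([C@@H](CO[Si](c2ccccc2)(c2ccccc2)C(C)(C)C)C(C)(C)[C@@H](CO)C(C)=C)c(OCOC)cc1OCOC
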